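Read from the SMILES, ring A (prenyl arm) is 2,6-cis, (2S,6R); ring B ((2E)-4-hydroxy-3-methylbut-2-enyl arm) is 2',6'-trans, (2'R,6'S); the C7–C7' polyene is all-E. C2 and C2' have the same spatial sense (the descriptor differs only because the hydroxylated arm outranks C3'), whereas C6 and C6' are opposite.
Retrosynthesis: cut C11=C12 and C11'=C12' (two Wittig reactions, C20 + C10 + C20), then C9–C10 and C7=C8 of each end group, then the side-arm CH2–CH= bonds (Negishi), then C2–C3 of each ring (lactone-bridged Claisen), then the lactones back to a 3,3-dimethylglutarate.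
Forward: half-ester acid chloride (made once, used for both rings) → N-acyl oxazolidinone → α-oxymethylation → ketone → tertiary allylic alkoxide closing a δ-lactone → ring-contracting Ireland–Claisen (ring A; then ring B by the same sequence in the enantiomeric auxiliary series) → side arms → C20 phosphonium salts → stepwise double Wittig with the C10 dialdehyde → ester cleavage.
Enabling feature: in each ring, C2 carries the first side-arm carbon (as a carboxyl) and C5 is a methyl-bearing alkene carbon. The C2 carboxyl can therefore be lactonised onto a C5 carbinol bearing methyl and vinyl (future C4, C3) across C1(Me)2–C6, and one [3,3] shift of the ketene acetal then forms C2–C3 and C4=C5 and closes the ring.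
Stereochemistry: C6/C6' from (S)- or (R)-4-benzyl-oxazolidinone; the carbinol centre by 1,2-induction (methyl onto the vinyl ketone for ring A, vinyl onto the methyl ketone for ring B); C2/C2' relayed from the carbinol through the boat; alkene geometry from the stabilised phosphonate, syn-carboalumination, and Wittig reactions with thermal equilibration.

Key step: step 7

Remark: the carbinol centres of 28 and 54 form as epimer mixtures that converge in the following step, and the double bonds made in steps 15, 32, 33 and 34 are taken as E after the crystallisation or thermal equilibration stated; carotenoid numbering (C1–C7, primed for ring B) is used in the Why lines.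

Step 1
Reactants: 1 3,3-dimethylglutaric anhydride
Product: 3 methyl 5-chloro-3,3-dimethyl-5-oxopentanoate, via half ester 2 (not isolated)
Conditions: MeOH, 65 °C; evaporate; then (COCl)2, DMF (cat.), CH2Cl2, 0 → 23 °C; concentrate below 30 °C, store as a CH2Cl2 stock solution at −20 °C
Reagents that add atoms: methanol CO; oxalyl chloride O=C(Cl)C(Cl)=O
Why: Alcoholysis of the symmetrical cyclic anhydride can open only one way and differentiates the two carboxyl carbons (future lactone carbonyl and future carbinol carbon C5), and DMF-catalysed chlorination of the free acid with oxalyl chloride then gives the acid chloride, which is kept cold and undistilled so that it cannot revert to the anhydride and which serves both ring series.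

Step 2
Reactants: 3 methyl 5-chloro-3,3-dimethyl-5-oxopentanoate; 4 (4S)-4-benzyl-1,3-oxazolidin-2-one
Product: 5 methyl 5-[(4S)-4-benzyl-2-oxo-1,3-oxazolidin-3-yl]-3,3-dimethyl-5-oxopentanoate
Conditions: Et3N, 4-(dimethylamino)pyridine (10 mol %), CH2Cl2, 0 → 23 °C
Reagents that add atoms: none
Why: N-Acylation of the oxazolidinone by the acid chloride under nucleophilic catalysis should occur only at the acyl chloride carbon, the methyl ester being far less electrophilic.

Step 3
Reactants: 5 methyl 5-[(4S)-4-benzyl-2-oxo-1,3-oxazolidin-3-yl]-3,3-dimethyl-5-oxopentanoate; 6 benzyl chloromethyl ether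
Product: 7 methyl (4R)-5-[(4S)-4-benzyl-2-oxo-1,3-oxazolidin-3-yl]-4-[(benzyloxy)methyl]-3,3-dimethyl-5-oxopentanoate
Conditions: TiCl4, i-Pr2NEt, CH2Cl2, 0 °C; then 6, 0 °C
Reagents that add atoms: none
Why: Oxazolidinone-directed alkylation of the chelated (Z)-titanium enolate (soft enolisation leaves the methyl ester alone) should take the benzyloxymethyl electrophile on the face opposite the auxiliary benzyl group, setting the future C6 as (R).

Step 4
Reactants: 7 methyl (4R)-5-[(4S)-4-benzyl-2-oxo-1,3-oxazolidin-3-yl]-4-[(benzyloxy)methyl]-3,3-dimethyl-5-oxopentanoate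
Product: 9 (2R)-2-[(benzyloxy)methyl]-5-methoxy-3,3-dimethyl-5-oxopentanoic acid, via peroxy acid 8 (not isolated)
Conditions: LiOH, H2O2, THF/H2O (3:1), 0 °C; Na2SO3 (aq); then 1 M HCl
Reagents that add atoms: hydrogen peroxide OO
Why: Hydroperoxide cleavage of the N-acyloxazolidinone at the exocyclic carbonyl should outrun hydroxide attack on the neopentyl-type methyl ester at 0 °C, and sulfite reduction of the peracid gives the acid without epimerisation while the auxiliary is recovered.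

Step 5
Reactants: 9 (2R)-2-[(benzyloxy)methyl]-5-methoxy-3,3-dimethyl-5-oxopentanoic acid; 10 tributyl(ethenyl)stannane
Product: 12 methyl (4R)-4-[(benzyloxy)methyl]-3,3-dimethyl-5-oxohept-6-enoate, via acid chloride 11 (not isolated)
Conditions: Me2C=C(Cl)NMe2, CH2Cl2, 23 °C; evaporate; then 10, Pd(PPh3)4 (5 mol %), THF, 50 °C
Reagents that add atoms: none
Why: Neutral acid chloride formation with the α-chloroenamine followed by Stille acylation at zerovalent palladium gives the vinyl ketone without any base, so neither the α-stereocentre nor the β-benzyloxy group is put at risk.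

Step 6
Reactants: 12 methyl (4R)-4-[(benzyloxy)methyl]-3,3-dimethyl-5-oxohept-6-enoate
Product: 14 (5R,6R)-5-[(benzyloxy)methyl]-6-ethenyl-4,4,6-trimethyloxan-2-one, via hydroxy ester 13 (not isolated)
Conditions: MeMgBr, CeCl3, THF, −78 °C; then 23 °C
Reagents that add atoms: methylmagnesium bromide C[Mg]Br
Why: Organocerium 1,2-addition to the enone (conjugate addition and enolisation suppressed) should occur antiperiplanar to the bulky tertiary alkyl group on the α-carbon, the same face a chelate to the benzyloxy oxygen would expose, so methyl enters cis and vinyl stays trans to the benzyloxymethyl group, and the tertiary alkoxide then closes the δ-lactone on the methyl ester.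

Step 7
Reactants: 14 (5R,6R)-5-[(benzyloxy)methyl]-6-ethenyl-4,4,6-trimethyloxan-2-one
Product: 17 (1S,5R)-5-[(benzyloxy)methyl]-4,6,6-trimethylcyclohex-3-ene-1-carboxylic acid, via silyl ketene acetal 15 (not isolated), via silyl ester 16 (not isolated)
Conditions: LiN(i-Pr)2, THF, −78 °C; Me3SiCl/Et3N, −78 → 23 °C; PhMe, 100 °C; then H2O/THF, 23 °C
Reagents that add atoms: none
Why: LiN(i-Pr)2 removes a proton from the only enolisable position (the CH2 next to the lactone carbonyl, future C2) and Me3SiCl traps the enolate on oxygen as cyclic ketene acetal 15, in which C2 and the vinyl group on the carbinol carbon C5 are held 1,4 across the ring; on heating, a concerted [3,3]-sigmatropic (Ireland–Claisen) shift joins C2 to the vinyl terminus C3, breaks the C5–O bond and turns the ring oxygen into the silyl ester carbonyl. The closest known reaction type is the ring-contracting ester-enolate Claisen rearrangement of 6-alkenyl-tetrahydropyran-2-one silyl ketene acetals to cyclohex-3-enecarboxylic acids. Ring A closes as a six-membered carbocycle by C–C bond formation in a boat-shaped, bicyclo[2.2.2]octane-like transition state whose two-atom bridge is the O–C(OSiMe3) unit (the tether excludes a chair), and the C4=C5 bond is necessarily cis within the ring. The new stereocentre C2 is controlled by the carbinol configuration at C5, because the bond can form only on the lactone face that carries the vinyl group; the benzyloxymethyl group at C6, trans to vinyl in 14, therefore ends on the same face of the new ring as the carboxyl group (2,6-cis). The step needs O- over C-silylation and rearrangement over ionisation or elimination at the tertiary allylic C–O bond; the cold in situ silyl chloride quench should secure the first and the methyl group on the carbinol carbon, which lowers the barrier of the shift, the second. Aqueous work-up hydrolyses silyl ester 16 to acid 17.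

Step 8
Reactants: 17 (1S,5R)-5-[(benzyloxy)methyl]-4,6,6-trimethylcyclohex-3-ene-1-carboxylic acid
Product: 18 [(1S,5R)-5-[(benzyloxy)methyl]-4,6,6-trimethylcyclohex-3-en-1-yl]methanol
Conditions: LiAlH4, THF, 0 → 40 °C
Reagents that add atoms: none
Why: Hydride reduction of the carboxylic acid to the primary alcohol leaves the ether, the alkene and both stereocentres untouched.

Step 9
Reactants: 18 [(1S,5R)-5-[(benzyloxy)methyl]-4,6,6-trimethylcyclohex-3-en-1-yl]methanol
Product: 19 ({[(1R,5S)-5-(iodomethyl)-2,6,6-trimethylcyclohex-2-en-1-yl]methoxy}methyl)benzene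
Conditions: I2, PPh3, imidazole, CH2Cl2, 0 → 23 °C
Reagents that add atoms: iodine II
Why: Appel-type iodination converts the primary alcohol into the iodide by SN2 displacement of the oxyphosphonium group.

Step 10
Reactants: 19 ({[(1R,5S)-5-(iodomethyl)-2,6,6-trimethylcyclohex-2-en-1-yl]methoxy}methyl)benzene; 20 1-bromo-2-methylprop-1-ene
Product: 22 ({[(1R,5S)-2,6,6-trimethyl-5-(3-methylbut-2-en-1-yl)cyclohex-2-en-1-yl]methoxy}methyl)benzene, via alkylzinc iodide 21 (not isolated)
Conditions: Zn, LiCl, THF, 40 °C; then 20, PdCl2(dppf) (5 mol %; dppf = 1,1'-bis(diphenylphosphino)ferrocene), THF, 50 °C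
Reagents that add atoms: none
Why: Zinc insertion into the primary C–I bond and Negishi sp3–sp2 coupling with the alkenyl bromide complete the prenyl arm with the double bond fixed in place, the bidentate phosphine favouring reductive elimination over β-hydride elimination.

Step 11
Reactants: 22 ({[(1R,5S)-2,6,6-trimethyl-5-(3-methylbut-2-en-1-yl)cyclohex-2-en-1-yl]methoxy}methyl)benzene
Product: 23 [(1R,5S)-2,6,6-trimethyl-5-(3-methylbut-2-en-1-yl)cyclohex-2-en-1-yl]methanol
Conditions: Na, NH3 (l), THF, −78 °C; then NH4Cl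
Reagents that add atoms: none
Why: Dissolving-metal (Birch-type) cleavage removes the benzyl ether while the isolated trisubstituted alkenes are not reduced and the homoallylic C–O bond is not cleaved.

Step 12
Reactants: 23 [(1R,5S)-2,6,6-trimethyl-5-(3-methylbut-2-en-1-yl)cyclohex-2-en-1-yl]methanol
Product: 24 (1R,5S)-2,6,6-trimethyl-5-(3-methylbut-2-en-1-yl)cyclohex-2-ene-1-carbaldehyde
Conditions: Dess–Martin periodinane, NaHCO3, CH2Cl2, 0 °C
Reagents that add atoms: none
Why: Buffered Dess–Martin oxidation should give the β,γ-unsaturated aldehyde without epimerising C6 or moving the ring double bond into conjugation, and the aldehyde is used at once.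

Step 13
Reactants: 24 (1R,5S)-2,6,6-trimethyl-5-(3-methylbut-2-en-1-yl)cyclohex-2-ene-1-carbaldehyde; 25 dimethyl (2-oxopropyl)phosphonate
Product: 26 (3E)-4-[(1R,5S)-2,6,6-trimethyl-5-(3-methylbut-2-en-1-yl)cyclohex-2-en-1-yl]but-3-en-2-one
Conditions: Ba(OH)2, THF/H2O (40:1), 23 °C
Reagents that add atoms: none
Why: Horner–Wadsworth–Emmons olefination with the stabilised β-ketophosphonate under mild Ba(OH)2 activation should give the (E)-enone faster than the α-centre can epimerise.

Step 14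
Reactants: 26 (3E)-4-[(1R,5S)-2,6,6-trimethyl-5-(3-methylbut-2-en-1-yl)cyclohex-2-en-1-yl]but-3-en-2-one; 27 vinylmagnesium bromide
Product: 28 (1E)-3-methyl-1-[(1R,5S)-2,6,6-trimethyl-5-(3-methylbut-2-en-1-yl)cyclohex-2-en-1-yl]penta-1,4-dien-3-ol
Conditions: THF, −78 → 0 °C; NH4Cl
Reagents that add atoms: none
Why: Copper-free Grignard 1,2-addition to the enone carbonyl gives the tertiary bis-allylic alcohol, whose new carbinol centre is lost in the next step.

Step 15
Reactants: 28 (1E)-3-methyl-1-[(1R,5S)-2,6,6-trimethyl-5-(3-methylbut-2-en-1-yl)cyclohex-2-en-1-yl]penta-1,4-dien-3-ol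
Product: 29 [(2E,4E)-3-methyl-5-[(1R,5S)-2,6,6-trimethyl-5-(3-methylbut-2-en-1-yl)cyclohex-2-en-1-yl]penta-2,4-dien-1-yl]triphenylphosphonium bromide
Conditions: Ph3P·HBr, MeOH/CH2Cl2, 0 → 23 °C; crystallisation
Reagents that add atoms: triphenylphosphonium bromide [Br-].c1ccc(cc1)[PH+](c1ccccc1)c1ccccc1
Why: Acid-induced ionisation of the tertiary bis-allylic alcohol and capture of the pentadienyl cation by PPh3 at the unhindered primary terminus (allylic transposition) gives the C20 Wittig salt, the (2E) isomer being expected to predominate and to be purified by crystallisation.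

Step 16
Reactants: 3 methyl 5-chloro-3,3-dimethyl-5-oxopentanoate; 30 (4R)-4-benzyl-1,3-oxazolidin-2-one
Product: 31 methyl 5-[(4R)-4-benzyl-2-oxo-1,3-oxazolidin-3-yl]-3,3-dimethyl-5-oxopentanoate
Conditions: Et3N, 4-(dimethylamino)pyridine (10 mol %), CH2Cl2, 0 → 23 °C
Reagents that add atoms: none
Why: The same catalysed N-acylation with acid chloride 3 as in step 2 introduces the enantiomeric auxiliary for ring B.

Step 17
Reactants: 31 methyl 5-[(4R)-4-benzyl-2-oxo-1,3-oxazolidin-3-yl]-3,3-dimethyl-5-oxopentanoate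
Product: 32 methyl (4S)-5-[(4R)-4-benzyl-2-oxo-1,3-oxazolidin-3-yl]-4-(hydroxymethyl)-3,3-dimethyl-5-oxopentanoate
Conditions: TiCl4, i-Pr2NEt, CH2Cl2, 0 °C; then 1,3,5-trioxane, TiCl4, 0 °C
Reagents that add atoms: 1,3,5-trioxane C1OCOCO1
Why: Aldol addition of the chelated (Z)-titanium enolate to formaldehyde released from trioxane should occur opposite the auxiliary benzyl group and set the future C6' as (S), the free hydroxyl allowing a silyl instead of a benzyl ether in this series.

Step 18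
Reactants: 32 methyl (4S)-5-[(4R)-4-benzyl-2-oxo-1,3-oxazolidin-3-yl]-4-(hydroxymethyl)-3,3-dimethyl-5-oxopentanoate
Product: 33 methyl (4S)-5-[(4R)-4-benzyl-2-oxo-1,3-oxazolidin-3-yl]-4-({[tert-butyl(dimethyl)silyl]oxy}methyl)-3,3-dimethyl-5-oxopentanoate
Conditions: t-BuMe2SiCl, imidazole, DMF, 23 °C
Reagents that add atoms: tert-butyl(chloro)dimethylsilane CC(C)(C)[Si](C)(C)Cl
Why: Silylation of the primary alcohol gives an ether that can later be cleaved by fluoride in the presence of the allylic pivalate and the alkenes of ring B.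

Step 19
Reactants: 33 methyl (4S)-5-[(4R)-4-benzyl-2-oxo-1,3-oxazolidin-3-yl]-4-({[tert-butyl(dimethyl)silyl]oxy}methyl)-3,3-dimethyl-5-oxopentanoate
Product: 35 (2S)-2-({[tert-butyl(dimethyl)silyl]oxy}methyl)-5-methoxy-3,3-dimethyl-5-oxopentanoic acid, via peroxy acid 34 (not isolated)
Conditions: LiOH, H2O2, THF/H2O (3:1), 0 °C; Na2SO3 (aq); then 1 M HCl (0 °C)
Reagents that add atoms: hydrogen peroxide OO
Why: Hydroperoxide cleavage of the imide and sulfite reduction, as in step 4, free the acid and return the auxiliary without touching the ester or the silyl ether.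

Step 20
Reactants: 35 (2S)-2-({[tert-butyl(dimethyl)silyl]oxy}methyl)-5-methoxy-3,3-dimethyl-5-oxopentanoic acid
Product: 37 methyl (4S)-4-({[tert-butyl(dimethyl)silyl]oxy}methyl)-3,3-dimethyl-5-oxohexanoate, via acid chloride 36 (not isolated)
Conditions: Me2C=C(Cl)NMe2, CH2Cl2, 23 °C; evaporate; then MeMgBr, Fe(acac)3 (3 mol %; acac = acetylacetonate), THF, −78 °C
Reagents that add atoms: methylmagnesium bromide C[Mg]Br
Why: Neutral acid chloride formation followed by iron-catalysed acylation of the Grignard reagent should stop at the methyl ketone and spare the ester and the silyl ether.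

Step 21
Reactants: 37 methyl (4S)-4-({[tert-butyl(dimethyl)silyl]oxy}methyl)-3,3-dimethyl-5-oxohexanoate; 27 vinylmagnesium bromide
Product: 39 (5S,6R)-5-({[tert-butyl(dimethyl)silyl]oxy}methyl)-6-ethenyl-4,4,6-trimethyloxan-2-one, via hydroxy ester 38 (not isolated)
Conditions: CeCl3, THF, −78 °C; then 23 °C
Reagents that add atoms: none
Why: Organocerium 1,2-addition to the hindered methyl ketone antiperiplanar to the tertiary alkyl group now places vinyl cis to the silyloxymethyl group (the roles of methyl and vinyl are exchanged relative to step 6), and the alkoxide lactonises onto the methyl ester.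

Step 22
Reactants: 39 (5S,6R)-5-({[tert-butyl(dimethyl)silyl]oxy}methyl)-6-ethenyl-4,4,6-trimethyloxan-2-one
Product: 42 (1S,5S)-5-({[tert-butyl(dimethyl)silyl]oxy}methyl)-4,6,6-trimethylcyclohex-3-ene-1-carboxylic acid, via silyl ketene acetal 40 (not isolated), via silyl ester 41 (not isolated)
Conditions: LiN(i-Pr)2, THF, −78 °C; Me3SiCl/Et3N, −78 → 23 °C; PhMe, 110 °C; then H2O/THF, 23 °C
Reagents that add atoms: none
Why: The same ring-contracting Ireland–Claisen rearrangement through the lactone-bridged boat closes ring B, the vinyl-bearing face again fixing C2', and because the silyloxymethyl group is cis to vinyl in 39 it ends trans to the carboxyl group (2',6'-trans).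

Step 23
Reactants: 42 (1S,5S)-5-({[tert-butyl(dimethyl)silyl]oxy}methyl)-4,6,6-trimethylcyclohex-3-ene-1-carboxylic acid
Product: 43 [(1S,5S)-5-({[tert-butyl(dimethyl)silyl]oxy}methyl)-4,6,6-trimethylcyclohex-3-en-1-yl]methanol
Conditions: LiAlH4, THF, 0 → 40 °C
Reagents that add atoms: none
Why: Hydride reduction of the acid to the primary alcohol is compatible with the silyl ether and the alkene.

Step 24
Reactants: 43 [(1S,5S)-5-({[tert-butyl(dimethyl)silyl]oxy}methyl)-4,6,6-trimethylcyclohex-3-en-1-yl]methanol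
Product: 44 tert-butyl{[(1S,5S)-5-(iodomethyl)-2,6,6-trimethylcyclohex-2-en-1-yl]methoxy}dimethylsilane
Conditions: I2, PPh3, imidazole, CH2Cl2, 0 → 23 °C
Reagents that add atoms: iodine II
Why: Appel-type iodination of the primary alcohol proceeds under buffered conditions that the silyl ether tolerates.

Step 25
Reactants: 45 prop-2-yn-1-ol
Product: 47 (2E)-3-iodo-2-methylprop-2-en-1-ol, via alkenylalane 46 (not isolated)
Conditions: AlMe3 (3 equiv), Cp2ZrCl2 (25 mol %), CH2Cl2, 0 → 23 °C; then I2, THF, −30 → 0 °C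
Reagents that add atoms: trimethylaluminium C[Al](C)C; iodine II
Why: Zirconium-catalysed syn-carboalumination of the alkyne (Negishi carboalumination) places methyl on C2 and aluminium cis to it on C3, and iodinolysis with retention gives the (E)-iodoalkene.

Step 26
Reactants: 47 (2E)-3-iodo-2-methylprop-2-en-1-ol
Product: 48 (2E)-3-iodo-2-methylprop-2-en-1-yl 2,2-dimethylpropanoate
Conditions: t-BuCOCl, pyridine, CH2Cl2, 0 → 23 °C
Reagents that add atoms: pivaloyl chloride CC(C)(C)C(Cl)=O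
Why: Acylation of the primary allylic alcohol installs a pivalate that should survive organozinc coupling, fluoride, Grignard addition at −78 °C and the acidic phosphonium salt formation.

Step 27
Reactants: 44 tert-butyl{[(1S,5S)-5-(iodomethyl)-2,6,6-trimethylcyclohex-2-en-1-yl]methoxy}dimethylsilane; 48 (2E)-3-iodo-2-methylprop-2-en-1-yl 2,2-dimethylpropanoate
Product: 50 (2E)-4-[(1R,5S)-5-({[tert-butyl(dimethyl)silyl]oxy}methyl)-4,6,6-trimethylcyclohex-3-en-1-yl]-2-methylbut-2-en-1-yl 2,2-dimethylpropanoate, via alkylzinc iodide 49 (not isolated)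
Conditions: Zn, LiCl, THF, 40 °C; then 48, Pd(PPh3)4 (5 mol %), THF, 23 °C
Reagents that add atoms: none
Why: Negishi sp3–sp2 coupling tolerates the ester, oxidative addition into the alkenyl C–I bond should be far faster than ionisation of the allylic pivalate, and the (E) geometry of the iodide is retained.

Step 28
Reactants: 50 (2E)-4-[(1R,5S)-5-({[tert-butyl(dimethyl)silyl]oxy}methyl)-4,6,6-trimethylcyclohex-3-en-1-yl]-2-methylbut-2-en-1-yl 2,2-dimethylpropanoate
Product: 51 (2E)-4-[(1R,5S)-5-(hydroxymethyl)-4,6,6-trimethylcyclohex-3-en-1-yl]-2-methylbut-2-en-1-yl 2,2-dimethylpropanoate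
Conditions: Bu4NF, THF, 0 → 23 °C
Reagents that add atoms: none
Why: Fluoride cleavage of the primary silyl ether frees the C7' alcohol while the pivalate is stable.

Step 29
Reactants: 51 (2E)-4-[(1R,5S)-5-(hydroxymethyl)-4,6,6-trimethylcyclohex-3-en-1-yl]-2-methylbut-2-en-1-yl 2,2-dimethylpropanoate
Product: 52 (2E)-4-[(1R,5S)-5-formyl-4,6,6-trimethylcyclohex-3-en-1-yl]-2-methylbut-2-en-1-yl 2,2-dimethylpropanoate
Conditions: Dess–Martin periodinane, NaHCO3, CH2Cl2, 0 °C
Reagents that add atoms: none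
Why: Buffered Dess–Martin oxidation gives the epimerisable β,γ-unsaturated aldehyde under non-basic conditions for immediate use.

Step 30
Reactants: 52 (2E)-4-[(1R,5S)-5-formyl-4,6,6-trimethylcyclohex-3-en-1-yl]-2-methylbut-2-en-1-yl 2,2-dimethylpropanoate; 25 dimethyl (2-oxopropyl)phosphonate
Product: 53 (2E)-2-methyl-4-[(1R,5S)-4,6,6-trimethyl-5-[(1E)-3-oxobut-1-en-1-yl]cyclohex-3-en-1-yl]but-2-en-1-yl 2,2-dimethylpropanoate
Conditions: Ba(OH)2, THF/H2O (40:1), 23 °C
Reagents that add atoms: none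
Why: The mild Horner–Wadsworth–Emmons olefination of step 13 gives the (E)-enone without hydrolysing the pivalate.

Step 31
Reactants: 53 (2E)-2-methyl-4-[(1R,5S)-4,6,6-trimethyl-5-[(1E)-3-oxobut-1-en-1-yl]cyclohex-3-en-1-yl]but-2-en-1-yl 2,2-dimethylpropanoate; 27 vinylmagnesium bromide
Product: 54 (2E)-4-[(1R,5S)-5-[(1E)-3-hydroxy-3-methylpenta-1,4-dien-1-yl]-4,6,6-trimethylcyclohex-3-en-1-yl]-2-methylbut-2-en-1-yl 2,2-dimethylpropanoate
Conditions: THF, −78 °C (1.2 equiv 27); NH4Cl
Reagents that add atoms: none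
Why: Grignard 1,2-addition to the ketone is much faster at −78 °C than attack on the hindered pivalate.

Step 32
Reactants: 54 (2E)-4-[(1R,5S)-5-[(1E)-3-hydroxy-3-methylpenta-1,4-dien-1-yl]-4,6,6-trimethylcyclohex-3-en-1-yl]-2-methylbut-2-en-1-yl 2,2-dimethylpropanoate
Product: 55 [(2E,4E)-5-[(1S,5R)-5-[(2E)-4-(2,2-dimethylpropanoyloxy)-3-methylbut-2-en-1-yl]-2,6,6-trimethylcyclohex-2-en-1-yl]-3-methylpenta-2,4-dien-1-yl]triphenylphosphonium bromide
Conditions: Ph3P·HBr, MeOH/CH2Cl2, 0 → 23 °C; crystallisation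
Reagents that add atoms: triphenylphosphonium bromide [Br-].c1ccc(cc1)[PH+](c1ccccc1)c1ccccc1
Why: The tertiary bis-allylic alcohol ionises far more readily than the primary allylic pivalate, so allylic transposition with PPh3 gives the C20 Wittig salt of ring B with the ester intact.

Step 33
Reactants: 29 [(2E,4E)-3-methyl-5-[(1R,5S)-2,6,6-trimethyl-5-(3-methylbut-2-en-1-yl)cyclohex-2-en-1-yl]penta-2,4-dien-1-yl]triphenylphosphonium bromide; 56 (2E,4E,6E)-2,7-dimethylocta-2,4,6-trienedial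
Product: 57 (2E,4E,6E,8E,10E,12E)-2,7,11-trimethyl-13-[(1R,5S)-2,6,6-trimethyl-5-(3-methylbut-2-en-1-yl)cyclohex-2-en-1-yl]trideca-2,4,6,8,10,12-hexaenal
Conditions: 56 (3 equiv), NaOMe, MeOH/CH2Cl2, 0 → 23 °C; then heptane, 98 °C
Reagents that add atoms: none
Why: Wittig olefination of the semi-stabilised C20 ylide with an excess of the symmetrical C10 dialdehyde should stop at mono-olefination, and heating equilibrates the new C11=C12 bond to E.

Step 34
Reactants: 57 (2E,4E,6E,8E,10E,12E)-2,7,11-trimethyl-13-[(1R,5S)-2,6,6-trimethyl-5-(3-methylbut-2-en-1-yl)cyclohex-2-en-1-yl]trideca-2,4,6,8,10,12-hexaenal; 55 [(2E,4E)-5-[(1S,5R)-5-[(2E)-4-(2,2-dimethylpropanoyloxy)-3-methylbut-2-en-1-yl]-2,6,6-trimethylcyclohex-2-en-1-yl]-3-methylpenta-2,4-dien-1-yl]triphenylphosphonium bromide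
Product: 58 (2S,6R,2'R,6'S)-2-(3-methylbut-2-enyl)-2'-[(2E)-3-methyl-4-(2,2-dimethylpropanoyloxy)but-2-enyl]-ε,ε-carotene
Conditions: 1,2-epoxybutane, EtOH, 75 °C; then heptane, 98 °C
Reagents that add atoms: none
Why: A second Wittig olefination under base-free epoxide conditions (the epoxide takes up HBr and liberates the ylide) joins the two halves without cleaving the pivalate, and heating equilibrates the polyene to all-E.

Step 35
Reactants: 58 (2S,6R,2'R,6'S)-2-(3-methylbut-2-enyl)-2'-[(2E)-3-methyl-4-(2,2-dimethylpropanoyloxy)but-2-enyl]-ε,ε-carotene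
Product: 59 (2S,6R,2'R,6'S)-2'-[(2E)-4-hydroxy-3-methylbut-2-enyl]-2-(3-methylbut-2-enyl)-ε,ε-carotene (CNP0304855.1)
Conditions: i-Bu2AlH, CH2Cl2, −78 °C; KNaC4H4O6 (aq); dark, argon
Reagents that add atoms: none
Why: Reductive cleavage of the pivalate by the aluminium hydride at low temperature releases the primary allylic alcohol and leaves the polyene and all four stereocentres untouched.

Compound list
1 | 3,3-dimethylglutaric anhydride | CC1(C)CC(=O)OC(=O)C1 | starting material
2 | 5-methoxy-3,3-dimethyl-5-oxopentanoic acid (not isolated) | COC(=O)CC(C)(C)CC(O)=O | intermediate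
3 | methyl 5-chloro-3,3-dimethyl-5-oxopentanoate | COC(=O)CC(C)(C)CC(Cl)=O | intermediate
4 | (4S)-4-benzyl-1,3-oxazolidin-2-one | O=C1OC[C@H](Cc2ccccc2)N1 | starting material
5 | methyl 5-[(4S)-4-benzyl-2-oxo-1,3-oxazolidin-3-yl]-3,3-dimethyl-5-oxopentanoate | COC(=O)CC(C)(C)CC(=O)N1[C@@H](Cc2ccccc2)COC1=O | intermediate
6 | benzyl chloromethyl ether | ClCOCc1ccccc1 | starting material
7 | methyl (4R)-5-[(4S)-4-benzyl-2-oxo-1,3-oxazolidin-3-yl]-4-[(benzyloxy)methyl]-3,3-dimethyl-5-oxopentanoate | COC(=O)CC(C)(C)[C@H](COCc1ccccc1)C(=O)N1[C@@H](Cc2ccccc2)COC1=O | intermediate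
8 | (2R)-2-[(benzyloxy)methyl]-5-methoxy-3,3-dimethyl-5-oxopentaneperoxoic acid (not isolated) | COC(=O)CC(C)(C)[C@H](COCc1ccccc1)C(=O)OO | intermediate
9 | (2R)-2-[(benzyloxy)methyl]-5-methoxy-3,3-dimethyl-5-oxopentanoic acid | COC(=O)CC(C)(C)[C@H](COCc1ccccc1)C(O)=O | intermediate
10 | tributyl(ethenyl)stannane | C=C[Sn](CCCC)(CCCC)CCCC | starting material
11 | methyl (4R)-4-[(benzyloxy)methyl]-5-chloro-3,3-dimethyl-5-oxopentanoate (not isolated) | COC(=O)CC(C)(C)[C@H](COCc1ccccc1)C(Cl)=O | intermediate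
12 | methyl (4R)-4-[(benzyloxy)methyl]-3,3-dimethyl-5-oxohept-6-enoate | COC(=O)CC(C)(C)[C@H](COCc1ccccc1)C(=O)C=C | intermediate
13 | methyl (4R,5R)-4-[(benzyloxy)methyl]-5-hydroxy-3,3,5-trimethylhept-6-enoate (formed as its alkoxide, not isolated) | COC(=O)CC(C)(C)[C@H](COCc1ccccc1)[C@](C)(O)C=C | intermediate
14 | (5R,6R)-5-[(benzyloxy)methyl]-6-ethenyl-4,4,6-trimethyloxan-2-one | C=C[C@@]1(C)OC(=O)CC(C)(C)[C@@H]1COCc1ccccc1 | intermediate
15 | {[(2R,3R)-3-[(benzyloxy)methyl]-2-ethenyl-2,4,4-trimethyl-3,4-dihydro-2H-pyran-6-yl]oxy}trimethylsilane (not isolated) | C=C[C@@]1(C)OC(O[Si](C)(C)C)=CC(C)(C)[C@@H]1COCc1ccccc1 | intermediate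
16 | trimethylsilyl (1S,5R)-5-[(benzyloxy)methyl]-4,6,6-trimethylcyclohex-3-ene-1-carboxylate (not isolated) | C[Si](C)(C)OC(=O)[C@H]1CC=C(C)[C@@H](COCc2ccccc2)C1(C)C | intermediate
17 | (1S,5R)-5-[(benzyloxy)methyl]-4,6,6-trimethylcyclohex-3-ene-1-carboxylic acid | OC(=O)[C@H]1CC=C(C)[C@@H](COCc2ccccc2)C1(C)C | intermediate
18 | [(1S,5R)-5-[(benzyloxy)methyl]-4,6,6-trimethylcyclohex-3-en-1-yl]methanol | OC[C@H]1CC=C(C)[C@@H](COCc2ccccc2)C1(C)C | intermediate
19 | ({[(1R,5S)-5-(iodomethyl)-2,6,6-trimethylcyclohex-2-en-1-yl]methoxy}methyl)benzene | IC[C@H]1CC=C(C)[C@@H](COCc2ccccc2)C1(C)C | intermediate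
20 | 1-bromo-2-methylprop-1-ene | CC(C)=CBr | starting material
21 | {[(1S,5R)-5-[(benzyloxy)methyl]-4,6,6-trimethylcyclohex-3-en-1-yl]methyl}(iodo)zinc (not isolated) | I[Zn]C[C@H]1CC=C(C)[C@@H](COCc2ccccc2)C1(C)C | intermediate
22 | ({[(1R,5S)-2,6,6-trimethyl-5-(3-methylbut-2-en-1-yl)cyclohex-2-en-1-yl]methoxy}methyl)benzene | CC(C)=CC[C@H]1CC=C(C)[C@@H](COCc2ccccc2)C1(C)C | intermediate
23 | [(1R,5S)-2,6,6-trimethyl-5-(3-methylbut-2-en-1-yl)cyclohex-2-en-1-yl]methanol | CC(C)=CC[C@H]1CC=C(C)[C@@H](CO)C1(C)C | intermediate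
24 | (1R,5S)-2,6,6-trimethyl-5-(3-methylbut-2-en-1-yl)cyclohex-2-ene-1-carbaldehyde | CC(C)=CC[C@H]1CC=C(C)[C@@H](C=O)C1(C)C | intermediate
25 | dimethyl (2-oxopropyl)phosphonate | COP(=O)(CC(C)=O)OC | starting material
26 | (3E)-4-[(1R,5S)-2,6,6-trimethyl-5-(3-methylbut-2-en-1-yl)cyclohex-2-en-1-yl]but-3-en-2-one | CC(C)=CC[C@H]1CC=C(C)[C@@H](/C=C/C(C)=O)C1(C)C | intermediate
27 | vinylmagnesium bromide | C=C[Mg]Br | starting material
28 | (1E)-3-methyl-1-[(1R,5S)-2,6,6-trimethyl-5-(3-methylbut-2-en-1-yl)cyclohex-2-en-1-yl]penta-1,4-dien-3-ol (both carbinol epimers) | CC(C)=CC[C@H]1CC=C(C)[C@@H](/C=C/C(C)(O)C=C)C1(C)C | intermediate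
29 | [(2E,4E)-3-methyl-5-[(1R,5S)-2,6,6-trimethyl-5-(3-methylbut-2-en-1-yl)cyclohex-2-en-1-yl]penta-2,4-dien-1-yl]triphenylphosphonium bromide | CC(C)=CC[C@H]1CC=C(C)[C@@H](/C=C/C(C)=C/C[P+](c2ccccc2)(c2ccccc2)c2ccccc2)C1(C)C.[Br-] | intermediate
30 | (4R)-4-benzyl-1,3-oxazolidin-2-one | O=C1OC[C@@H](Cc2ccccc2)N1 | starting material
31 | methyl 5-[(4R)-4-benzyl-2-oxo-1,3-oxazolidin-3-yl]-3,3-dimethyl-5-oxopentanoate | COC(=O)CC(C)(C)CC(=O)N1[C@H](Cc2ccccc2)COC1=O | intermediate
32 | methyl (4S)-5-[(4R)-4-benzyl-2-oxo-1,3-oxazolidin-3-yl]-4-(hydroxymethyl)-3,3-dimethyl-5-oxopentanoate | COC(=O)CC(C)(C)[C@@H](CO)C(=O)N1[C@H](Cc2ccccc2)COC1=O | intermediate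
33 | methyl (4S)-5-[(4R)-4-benzyl-2-oxo-1,3-oxazolidin-3-yl]-4-({[tert-butyl(dimethyl)silyl]oxy}methyl)-3,3-dimethyl-5-oxopentanoate | COC(=O)CC(C)(C)[C@@H](CO[Si](C)(C)C(C)(C)C)C(=O)N1[C@H](Cc2ccccc2)COC1=O | intermediate
34 | (2S)-2-({[tert-butyl(dimethyl)silyl]oxy}methyl)-5-methoxy-3,3-dimethyl-5-oxopentaneperoxoic acid (not isolated) | COC(=O)CC(C)(C)[C@@H](CO[Si](C)(C)C(C)(C)C)C(=O)OO | intermediate
35 | (2S)-2-({[tert-butyl(dimethyl)silyl]oxy}methyl)-5-methoxy-3,3-dimethyl-5-oxopentanoic acid | COC(=O)CC(C)(C)[C@@H](CO[Si](C)(C)C(C)(C)C)C(O)=O | intermediate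
36 | methyl (4S)-4-({[tert-butyl(dimethyl)silyl]oxy}methyl)-5-chloro-3,3-dimethyl-5-oxopentanoate (not isolated) | COC(=O)CC(C)(C)[C@@H](CO[Si](C)(C)C(C)(C)C)C(Cl)=O | intermediate
37 | methyl (4S)-4-({[tert-butyl(dimethyl)silyl]oxy}methyl)-3,3-dimethyl-5-oxohexanoate | COC(=O)CC(C)(C)[C@@H](CO[Si](C)(C)C(C)(C)C)C(C)=O | intermediate
38 | methyl (4S,5R)-4-({[tert-butyl(dimethyl)silyl]oxy}methyl)-5-hydroxy-3,3,5-trimethylhept-6-enoate (formed as its alkoxide, not isolated) | COC(=O)CC(C)(C)[C@@H](CO[Si](C)(C)C(C)(C)C)[C@](C)(O)C=C | intermediate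
39 | (5S,6R)-5-({[tert-butyl(dimethyl)silyl]oxy}methyl)-6-ethenyl-4,4,6-trimethyloxan-2-one | C=C[C@@]1(C)OC(=O)CC(C)(C)[C@H]1CO[Si](C)(C)C(C)(C)C | intermediate
40 | tert-butyl{[(2R,3S)-2-ethenyl-2,4,4-trimethyl-6-[(trimethylsilyl)oxy]-3,4-dihydro-2H-pyran-3-yl]methoxy}dimethylsilane (not isolated) | C=C[C@@]1(C)OC(O[Si](C)(C)C)=CC(C)(C)[C@H]1CO[Si](C)(C)C(C)(C)C | intermediate
41 | trimethylsilyl (1S,5S)-5-({[tert-butyl(dimethyl)silyl]oxy}methyl)-4,6,6-trimethylcyclohex-3-ene-1-carboxylate (not isolated) | C[Si](C)(C)OC(=O)[C@H]1CC=C(C)[C@H](CO[Si](C)(C)C(C)(C)C)C1(C)C | intermediate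
42 | (1S,5S)-5-({[tert-butyl(dimethyl)silyl]oxy}methyl)-4,6,6-trimethylcyclohex-3-ene-1-carboxylic acid | OC(=O)[C@H]1CC=C(C)[C@H](CO[Si](C)(C)C(C)(C)C)C1(C)C | intermediate
43 | [(1S,5S)-5-({[tert-butyl(dimethyl)silyl]oxy}methyl)-4,6,6-trimethylcyclohex-3-en-1-yl]methanol | OC[C@H]1CC=C(C)[C@H](CO[Si](C)(C)C(C)(C)C)C1(C)C | intermediate
44 | tert-butyl{[(1S,5S)-5-(iodomethyl)-2,6,6-trimethylcyclohex-2-en-1-yl]methoxy}dimethylsilane | IC[C@H]1CC=C(C)[C@H](CO[Si](C)(C)C(C)(C)C)C1(C)C | intermediate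
45 | prop-2-yn-1-ol | C#CCO | starting material
46 | dimethyl[(1E)-3-[(dimethylalumanyl)oxy]-2-methylprop-1-en-1-yl]alumane (not isolated) | C[Al](C)OC/C(C)=C/[Al](C)C | intermediate
47 | (2E)-3-iodo-2-methylprop-2-en-1-ol | OC/C(C)=C/I | intermediate
48 | (2E)-3-iodo-2-methylprop-2-en-1-yl 2,2-dimethylpropanoate | CC(C)(C)C(=O)OC/C(C)=C/I | intermediate
49 | {[(1S,5S)-5-({[tert-butyl(dimethyl)silyl]oxy}methyl)-4,6,6-trimethylcyclohex-3-en-1-yl]methyl}(iodo)zinc (not isolated) | I[Zn]C[C@H]1CC=C(C)[C@H](CO[Si](C)(C)C(C)(C)C)C1(C)C | intermediate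
50 | (2E)-4-[(1R,5S)-5-({[tert-butyl(dimethyl)silyl]oxy}methyl)-4,6,6-trimethylcyclohex-3-en-1-yl]-2-methylbut-2-en-1-yl 2,2-dimethylpropanoate | CC(C)(C)C(=O)OC/C(C)=C/C[C@H]1CC=C(C)[C@H](CO[Si](C)(C)C(C)(C)C)C1(C)C | intermediate
51 | (2E)-4-[(1R,5S)-5-(hydroxymethyl)-4,6,6-trimethylcyclohex-3-en-1-yl]-2-methylbut-2-en-1-yl 2,2-dimethylpropanoate | CC(C)(C)C(=O)OC/C(C)=C/C[C@H]1CC=C(C)[C@H](CO)C1(C)C | intermediate
52 | (2E)-4-[(1R,5S)-5-formyl-4,6,6-trimethylcyclohex-3-en-1-yl]-2-methylbut-2-en-1-yl 2,2-dimethylpropanoate | CC(C)(C)C(=O)OC/C(C)=C/C[C@H]1CC=C(C)[C@H](C=O)C1(C)C | intermediate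
53 | (2E)-2-methyl-4-[(1R,5S)-4,6,6-trimethyl-5-[(1E)-3-oxobut-1-en-1-yl]cyclohex-3-en-1-yl]but-2-en-1-yl 2,2-dimethylpropanoate | CC(C)(C)C(=O)OC/C(C)=C/C[C@H]1CC=C(C)[C@H](/C=C/C(C)=O)C1(C)C | intermediate
54 | (2E)-4-[(1R,5S)-5-[(1E)-3-hydroxy-3-methylpenta-1,4-dien-1-yl]-4,6,6-trimethylcyclohex-3-en-1-yl]-2-methylbut-2-en-1-yl 2,2-dimethylpropanoate (both carbinol epimers) | CC(C)(C)C(=O)OC/C(C)=C/C[C@H]1CC=C(C)[C@H](/C=C/C(C)(O)C=C)C1(C)C | intermediate
55 | [(2E,4E)-5-[(1S,5R)-5-[(2E)-4-(2,2-dimethylpropanoyloxy)-3-methylbut-2-en-1-yl]-2,6,6-trimethylcyclohex-2-en-1-yl]-3-methylpenta-2,4-dien-1-yl]triphenylphosphonium bromide | CC(C)(C)C(=O)OC/C(C)=C/C[C@H]1CC=C(C)[C@H](/C=C/C(C)=C/C[P+](c2ccccc2)(c2ccccc2)c2ccccc2)C1(C)C.[Br-] | intermediate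
56 | (2E,4E,6E)-2,7-dimethylocta-2,4,6-trienedial | O=C/C(C)=C/C=C/C=C(C)/C=O | starting material
57 | (2E,4E,6E,8E,10E,12E)-2,7,11-trimethyl-13-[(1R,5S)-2,6,6-trimethyl-5-(3-methylbut-2-en-1-yl)cyclohex-2-en-1-yl]trideca-2,4,6,8,10,12-hexaenal | CC(C)=CC[C@H]1CC=C(C)[C@@H](/C=C/C(C)=C/C=C/C(C)=C/C=C/C=C(C)/C=O)C1(C)C | intermediate
58 | (2S,6R,2'R,6'S)-2-(3-methylbut-2-enyl)-2'-[(2E)-3-methyl-4-(2,2-dimethylpropanoyloxy)but-2-enyl]-ε,ε-carotene | CC(C)=CC[C@H]1CC=C(C)[C@@H](/C=C/C(C)=C/C=C/C(C)=C/C=C/C=C(C)/C=C/C=C(C)/C=C/[C@H]2C(C)=CC[C@H](C/C=C(\C)COC(=O)C(C)(C)C)C2(C)C)C1(C)C | intermediate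
59 | (2S,6R,2'R,6'S)-2'-[(2E)-4-hydroxy-3-methylbut-2-enyl]-2-(3-methylbut-2-enyl)-ε,ε-carotene (CNP0304855.1) | CC(C)=CC[C@H]1CC=C(C)[C@@H](/C=C/C(C)=C/C=C/C(C)=C/C=C/C=C(C)/C=C/C=C(C)/C=C/[C@H]2C(C)=CC[C@H](C/C=C(\C)CO)C2(C)C)C1(C)C | target

Total step count: 35.
Longest linear sequence: 18 steps (1, 2–15, 33, 34, 35; the ring B branch 1, 16–24, 27–32, 34, 35 is equally long).

Steps most likely to fail

Step 6. The unsubstituted enone terminus of 12 may take the methyl nucleophile in conjugate fashion or polymerise, and facial discrimination may be incomplete. The fallback sets out from acid 9 and comes back at lactone 14. Acid chloride 11, made as in step 5, would be coupled under the same Stille conditions with tributyl[(trimethylsilyl)ethynyl]stannane to give the silyl ynone methyl (4R)-4-[(benzyloxy)methyl]-3,3-dimethyl-5-oxo-7-(trimethylsilyl)hept-6-ynoate F1, whose β-carbon is blocked. Addition of MeMgBr/CeCl3 with the same 1,2-induction and lactonisation should give (5R,6S)-5-[(benzyloxy)methyl]-4,4,6-trimethyl-6-[(trimethylsilyl)ethynyl]oxan-2-one F2 (same spatial arrangement as 14; the descriptor changes because the alkyne outranks C5). Bu4NF buffered with AcOH would give (5R,6S)-5-[(benzyloxy)methyl]-6-ethynyl-4,4,6-trimethyloxan-2-one F3, and semihydrogenation (H2, Pd/CaCO3 poisoned with Pb(OAc)2, quinoline) returns to 14.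

Step 13 (and its ring B twin, step 30). The β,γ-unsaturated aldehyde may epimerise at C6 or isomerise into conjugation under the basic olefination. The fallback sets out from alcohol 23 and comes back at phosphonium salt 29, so that C6 is never alpha to a carbonyl. Mitsunobu reaction with 1-phenyl-1H-tetrazole-5-thiol would give 1-phenyl-5-({[(1R,5S)-2,6,6-trimethyl-5-(3-methylbut-2-en-1-yl)cyclohex-2-en-1-yl]methyl}sulfanyl)-1H-tetrazole F4, and oxidation with (NH4)6Mo7O24/H2O2 the sulfone 1-phenyl-5-({[(1R,5S)-2,6,6-trimethyl-5-(3-methylbut-2-en-1-yl)cyclohex-2-en-1-yl]methyl}sulfonyl)-1H-tetrazole F5. Julia–Kocienski olefination (KN(SiMe3)2, THF, −78 °C) with (2E)-4-{[tert-butyl(dimethyl)silyl]oxy}-2-methylbut-2-enal would then give tert-butyldimethyl{[(2E,4E)-3-methyl-5-[(1R,5S)-2,6,6-trimethyl-5-(3-methylbut-2-en-1-yl)cyclohex-2-en-1-yl]penta-2,4-dien-1-yl]oxy}silane F6. Ph3P·HBr in MeOH should cleave the silyl ether and convert the dienyl alcohol directly into 29.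

Step 3. Capture of the neopentyl-type titanium enolate by the bulky benzyloxymethyl cation may be slow, letting the chloromethyl ether decompose and selectivity erode. The fallback sets out from imide 5 and comes back at 7. It replaces the alkylation by the aldol addition to formaldehyde used for ring B (TiCl4, i-Pr2NEt; 1,3,5-trioxane, TiCl4), which would give methyl (4R)-5-[(4S)-4-benzyl-2-oxo-1,3-oxazolidin-3-yl]-4-(hydroxymethyl)-3,3-dimethyl-5-oxopentanoate F7. Acid-catalysed O-benzylation with benzyl 2,2,2-trichloroacetimidate and catalytic CF3SO3H then gives 7.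

Further compounds
F1 | step 6 | methyl (4R)-4-[(benzyloxy)methyl]-3,3-dimethyl-5-oxo-7-(trimethylsilyl)hept-6-ynoate | COC(=O)CC(C)(C)[C@H](COCc1ccccc1)C(=O)C#C[Si](C)(C)C
F2 | step 6 | (5R,6S)-5-[(benzyloxy)methyl]-4,4,6-trimethyl-6-[(trimethylsilyl)ethynyl]oxan-2-one | C[Si](C)(C)C#C[C@@]1(C)OC(=O)CC(C)(C)[C@@H]1COCc1ccccc1
F3 | step 6 | (5R,6S)-5-[(benzyloxy)methyl]-6-ethynyl-4,4,6-trimethyloxan-2-one | C#C[C@@]1(C)OC(=O)CC(C)(C)[C@@H]1COCc1ccccc1
F4 | step 13 | 1-phenyl-5-({[(1R,5S)-2,6,6-trimethyl-5-(3-methylbut-2-en-1-yl)cyclohex-2-en-1-yl]methyl}sulfanyl)-1H-tetrazole | CC(C)=CC[C@H]1CC=C(C)[C@@H](CSc2nnnn2-c2ccccc2)C1(C)C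
F5 | step 13 | 1-phenyl-5-({[(1R,5S)-2,6,6-trimethyl-5-(3-methylbut-2-en-1-yl)cyclohex-2-en-1-yl]methyl}sulfonyl)-1H-tetrazole | CC(C)=CC[C@H]1CC=C(C)[C@@H](CS(=O)(=O)c2nnnn2-c2ccccc2)C1(C)C
F6 | step 13 | tert-butyldimethyl{[(2E,4E)-3-methyl-5-[(1R,5S)-2,6,6-trimethyl-5-(3-methylbut-2-en-1-yl)cyclohex-2-en-1-yl]penta-2,4-dien-1-yl]oxy}silane | CC(C)=CC[C@H]1CC=C(C)[C@@H](/C=C/C(C)=C/CO[Si](C)(C)C(C)(C)C)C1(C)C
F7 | step 3 | methyl (4R)-5-[(4S)-4-benzyl-2-oxo-1,3-oxazolidin-3-yl]-4-(hydroxymethyl)-3,3-dimethyl-5-oxopentanoate | COC(=O)CC(C)(C)[C@H](CO)C(=O)N1[C@@H](Cc2ccccc2)COC1=O
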